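**Strategy.** The trans-2,3-dioxygenated dihydrofuran ring is read as the anti-opening product of an epoxide: O1 sits on C2, which is allylic to the 1-formylvinyl group and vicinal to the acetoxy carbon C3. The ring is therefore closed at the O1–C2 bond, when the ortho phenoxide of an (R,R)-trans vinyl epoxide spanning C2–C3 attacks allylic C2 with inversion; the freed C3 alkoxide is acetylated in the same flask. The precursor is an aryl silyl ether made by Shi epoxidation of an (E)-aryl diene. The carbinol centre comes from a Noyori transfer hydrogenation, and the enal from late allylic oxidation of an isopropenyl group.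

Key step: step 4

Remark on the chemistry: benzofuran numbering is used (O1, C2, C3, C3a, C4–C7, C7a). The target is taken as the trans-(2S,3R) isomer with an (R)-1-(acyloxy)ethyl group at C5 and a (Z)-2-methylbut-2-enoate (angelate). Compounds 1, 3, 4 and 12 are assumed to be catalogue chemicals.

**Step 1**
Reactants: 1 1-(3-bromo-4-hydroxyphenyl)ethanone
Product: 2 1-[3-bromo-4-(triisopropylsilyloxy)phenyl]ethanone
Conditions: TIPSCl, imidazole, DMF, 25 °C
Reagents that add atoms: triisopropylsilyl chloride, CC(C)[Si](Cl)(C(C)C)C(C)C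
Why: Silyl ether protection of the acidic phenol with a bulky silyl chloride under imidazole catalysis masks the nucleophile of the key step in a form that should survive cross-coupling and epoxidation and is removed by fluoride.

**Step 2**
Reactants: 2 1-[3-bromo-4-(triisopropylsilyloxy)phenyl]ethanone; 3 2-methylbut-1-en-3-yne; 4 pinacolborane
Product: 6 1-[3-[(1E)-3-methylbuta-1,3-dien-1-yl]-4-(triisopropylsilyloxy)phenyl]ethanone, via dienylboronate 5 (not isolated)
Conditions: 3, 4, Cp2Zr(H)Cl (5 mol %), Et3N (10 mol %), neat, sealed tube, 40 °C; then 2, Pd(OAc)2 (3 mol %), SPhos (6 mol %), K3PO4, THF–H2O (10:1), 50 °C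
Reagents that add atoms: none
Why: Zirconocene-catalysed syn hydroboration of the terminal alkyne of 3 should give the (E)-dienylboronate 5 chemoselectively, and its Suzuki–Miyaura coupling with the aryl bromide under zerovalent palladium catalysis proceeds with retention of alkene geometry, so the (E)-configuration needed for the trans-epoxide is fixed here.

**Step 3**
Reactants: 6 1-[3-[(1E)-3-methylbuta-1,3-dien-1-yl]-4-(triisopropylsilyloxy)phenyl]ethanone
Product: 7 1-[3-[(2R,3R)-3-(prop-1-en-2-yl)oxiran-2-yl]-4-(triisopropylsilyloxy)phenyl]ethanone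
Conditions: D-fructose-derived Shi ketone (30 mol %), Oxone (2KHSO5·KHSO4·K2SO4), K2CO3, n-Bu4NHSO4 (catalytic), MeCN–CH2(OMe)2, aqueous Na2B4O7/Na2EDTA buffer (pH 10.5), 0 °C
Reagents that add atoms: potassium peroxymonosulfate (KHSO5), [K+].[O-]S(=O)(=O)OO
Why: Shi asymmetric epoxidation through the chiral dioxirane and a spiro transition state should epoxidise the electron-rich trans-disubstituted styrenyl alkene in preference to the 1,1-disubstituted isopropenyl alkene, and the D-fructose-derived ketone delivers oxygen to the face that gives the (R,R)-epoxide, as it does for trans-β-methylstyrene, which sets C2 and C3 together by reagent control.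

**Step 4**
Reactants: 7 1-[3-[(2R,3R)-3-(prop-1-en-2-yl)oxiran-2-yl]-4-(triisopropylsilyloxy)phenyl]ethanone
Product: 10 (2S,3R)-5-acetyl-2-(prop-1-en-2-yl)-2,3-dihydro-1-benzofuran-3-yl acetate, via phenoxide 8 (not isolated), via alkoxide 9 (not isolated)
Conditions: n-Bu4NF (1.1 equiv), THF, 0 to 25 °C; then Ac2O (3 equiv), DMAP (10 mol %), 0 °C, same flask
Reagents that add atoms: acetic anhydride, CC(=O)OC(C)=O
Why: Fluoride cleaves the aryl silyl ether and the tetrabutylammonium phenoxide 8 attacks the allylic oxirane carbon C2 from the side opposite its C–O bond, which opens the epoxide to the C3 alkoxide 9, and this is acetylated in the same flask. The closest known reaction type is the base-induced cyclisation of 2-(oxiranyl)phenols and of 3,4-epoxy alcohols to 3-hydroxy-2,3-dihydrobenzofurans and 3-hydroxytetrahydrofurans. The dihydrofuran ring closes in the 5-endo epoxide-opening mode (5-endo-tet), because both oxirane carbons end up in the new ring. C2 is set by SN2 inversion of the (R)-oxirane carbon to (S), while C3 keeps its C–O bond and its (R) configuration, so the trans-epoxide is relayed into the trans-2,3 pattern. The step needs attack at C2 only: closure at benzylic C3 would give a four-membered ring, SN2' closure at the alkene CH2 terminus would give a seven-membered ring through a strained cisoid transition state, and the allylic character of C2 lowers the SN2 barrier. The para-acetyl group tempers the phenoxide, so push-pull opening of the benzylic C3–O bond to an ortho-quinone methide, with loss of configuration at C3, is not expected.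

**Step 5**
Reactants: 10 (2S,3R)-5-acetyl-2-(prop-1-en-2-yl)-2,3-dihydro-1-benzofuran-3-yl acetate
Product: 11 (2S,3R)-5-[(1R)-1-hydroxyethyl]-2-(prop-1-en-2-yl)-2,3-dihydro-1-benzofuran-3-yl acetate
Conditions: RuCl[(R,R)-TsDPEN](p-cymene) (1 mol %), HCO2H–Et3N (5:2), CH2Cl2, 30 °C
Reagents that add atoms: none
Why: Noyori asymmetric transfer hydrogenation of the aryl methyl ketone with the (R,R)-TsDPEN ruthenium hydride should deliver hydride to the face that gives the (R)-1-arylethanol (reagent control through the CH/π-organised six-membered transition state) and leave the alkene, the acetate and the ring stereocentres untouched.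

**Step 6**
Reactants: 11 (2S,3R)-5-[(1R)-1-hydroxyethyl]-2-(prop-1-en-2-yl)-2,3-dihydro-1-benzofuran-3-yl acetate; 12 angelic acid
Product: 14 (1R)-1-[(2S,3R)-3-acetoxy-2-(prop-1-en-2-yl)-2,3-dihydro-1-benzofuran-5-yl]ethyl (2Z)-2-methylbut-2-enoate, via mixed anhydride 13 (not isolated)
Conditions: 12, 2,4,6-trichlorobenzoyl chloride, Et3N, toluene, 25 °C; then 11, toluene, 75 °C (no DMAP)
Reagents that add atoms: none
Why: Yamaguchi-type esterification through the preformed mixed anhydride 13 without a nucleophilic amine catalyst acylates the secondary alcohol at oxygen with retention at the carbinol carbon and avoids the addition–elimination pathway that isomerises angelates to tiglates.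

**Step 7**
Reactants: 14 (1R)-1-[(2S,3R)-3-acetoxy-2-(prop-1-en-2-yl)-2,3-dihydro-1-benzofuran-5-yl]ethyl (2Z)-2-methylbut-2-enoate
Product: 16 (1R)-1-[(2S,3R)-3-acetoxy-2-(3-oxoprop-1-en-2-yl)-2,3-dihydro-1-benzofuran-5-yl]ethyl (2Z)-2-methylbut-2-enoate, via allylic alcohol 15 (not isolated)
Conditions: SeO2 (0.5 equiv), t-BuOOH (2 equiv), CH2Cl2, 0 to 25 °C; then activated MnO2 (excess), 25 °C, same flask
Reagents that add atoms: tert-butyl hydroperoxide, CC(C)(C)OO (terminal oxygen source, passed on through selenium dioxide, O=[Se]=O)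
Why: Riley allylic oxidation (selenium dioxide ene reaction at the only electron-rich alkene, then [2,3]-sigmatropic shift) should oxidise the isopropenyl methyl group, the conjugated angelate alkene being too electron-poor and the C2–H hindered and deactivated by oxygen, and MnO2 then oxidises the allylic alcohol 15 selectively to the enal without touching the esters or any stereocentre.

**Compound list**
1 | 1-(3-bromo-4-hydroxyphenyl)ethanone | CC(=O)c1ccc(O)c(Br)c1 | starting material
2 | 1-[3-bromo-4-(triisopropylsilyloxy)phenyl]ethanone | CC(=O)c1ccc(O[Si](C(C)C)(C(C)C)C(C)C)c(Br)c1 | intermediate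
3 | 2-methylbut-1-en-3-yne | C=C(C)C#C | starting material
4 | pinacolborane (4,4,5,5-tetramethyl-1,3,2-dioxaborolane) | CC1(C)OBOC1(C)C | starting material
5 | (E)-4,4,5,5-tetramethyl-2-(3-methylbuta-1,3-dien-1-yl)-1,3,2-dioxaborolane | C=C(C)/C=C/B1OC(C)(C)C(C)(C)O1 | intermediate (not isolated)
6 | 1-[3-[(1E)-3-methylbuta-1,3-dien-1-yl]-4-(triisopropylsilyloxy)phenyl]ethanone | CC(=O)c1ccc(O[Si](C(C)C)(C(C)C)C(C)C)c(/C=C/C(C)=C)c1 | intermediate
7 | 1-[3-[(2R,3R)-3-(prop-1-en-2-yl)oxiran-2-yl]-4-(triisopropylsilyloxy)phenyl]ethanone | C=C(C)[C@H]1O[C@@H]1c1cc(C(C)=O)ccc1O[Si](C(C)C)(C(C)C)C(C)C | intermediate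
8 | tetrabutylammonium 4-acetyl-2-[(2R,3R)-3-(prop-1-en-2-yl)oxiran-2-yl]phenoxide | C=C(C)[C@H]1O[C@@H]1c1cc(C(C)=O)ccc1[O-].CCCC[N+](CCCC)(CCCC)CCCC | intermediate (not isolated)
9 | tetrabutylammonium (2S,3R)-5-acetyl-2-(prop-1-en-2-yl)-2,3-dihydro-1-benzofuran-3-olate | C=C(C)[C@@H]1Oc2ccc(C(C)=O)cc2[C@H]1[O-].CCCC[N+](CCCC)(CCCC)CCCC | intermediate (not isolated)
10 | (2S,3R)-5-acetyl-2-(prop-1-en-2-yl)-2,3-dihydro-1-benzofuran-3-yl acetate | C=C(C)[C@@H]1Oc2ccc(C(C)=O)cc2[C@H]1OC(C)=O | intermediate
11 | (2S,3R)-5-[(1R)-1-hydroxyethyl]-2-(prop-1-en-2-yl)-2,3-dihydro-1-benzofuran-3-yl acetate | C=C(C)[C@@H]1Oc2ccc([C@@H](C)O)cc2[C@H]1OC(C)=O | intermediate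
12 | angelic acid, (2Z)-2-methylbut-2-enoic acid | C/C=C(/C)C(=O)O | starting material
13 | (2Z)-2-methylbut-2-enoic 2,4,6-trichlorobenzoic anhydride | C/C=C(/C)C(=O)OC(=O)c1c(Cl)cc(Cl)cc1Cl | intermediate (not isolated)
14 | (1R)-1-[(2S,3R)-3-acetoxy-2-(prop-1-en-2-yl)-2,3-dihydro-1-benzofuran-5-yl]ethyl (2Z)-2-methylbut-2-enoate | C=C(C)[C@@H]1Oc2ccc([C@@H](C)OC(=O)/C(C)=C\C)cc2[C@H]1OC(C)=O | intermediate
15 | (1R)-1-[(2S,3R)-3-acetoxy-2-(3-hydroxyprop-1-en-2-yl)-2,3-dihydro-1-benzofuran-5-yl]ethyl (2Z)-2-methylbut-2-enoate | C=C(CO)[C@@H]1Oc2ccc([C@@H](C)OC(=O)/C(C)=C\C)cc2[C@H]1OC(C)=O | intermediate (not isolated)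
16 | (1R)-1-[(2S,3R)-3-acetoxy-2-(3-oxoprop-1-en-2-yl)-2,3-dihydro-1-benzofuran-5-yl]ethyl (2Z)-2-methylbut-2-enoate | C=C(C=O)[C@@H]1Oc2ccc([C@@H](C)OC(=O)/C(C)=C\C)cc2[C@H]1OC(C)=O | target

**Step count and risks**

Total step count: 7. Longest linear sequence: 7 steps (steps 1 to 7, from compound 1).

The three steps most likely to fail:

Step 7. The ene reaction may take the C2–H instead of a methyl hydrogen, which would open or aromatise the dihydrofuran ring. The hydroxylation may also be slow next to the oxygenated C2, and the γ-acetoxy enal may lose acetic acid towards the benzofuran. The fallback sets out from 14 and replaces oxygen transfer by halogen transfer. Ene-type allylic chlorination with NaOCl and CeCl3·7H2O in CH2Cl2–H2O at 0 °C should give (1R)-1-[(2S,3R)-3-acetoxy-2-(3-chloroprop-1-en-2-yl)-2,3-dihydro-1-benzofuran-5-yl]ethyl (2Z)-2-methylbut-2-enoate F1. Ganem oxidation of the allylic chloride with anhydrous trimethylamine N-oxide in DMSO at 25 °C should then turn CH2Cl into CHO and come back to the route at 16.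

Step 3. Site selectivity between the two alkenes of the diene may be poor (epoxidation of the isopropenyl unit or double epoxidation), and the aryl silyl ether may be lost at pH 10.5 before the alkene has reacted. The fallback sets out from 2 and removes the second alkene during the epoxidation. Hydroboration of 2-methylbut-3-yn-2-ol with 4 under Cp2Zr(H)Cl catalysis should give (E)-2-methyl-4-(4,4,5,5-tetramethyl-1,3,2-dioxaborolan-2-yl)but-3-en-2-ol F2. Suzuki–Miyaura coupling of F2 with 2 under the conditions of step 2 should give 1-[3-[(1E)-3-hydroxy-3-methylbut-1-en-1-yl]-4-(triisopropylsilyloxy)phenyl]ethanone F3. Shi epoxidation of its only alkene with the same ketone should give 1-[3-[(2R,3S)-3-(2-hydroxypropan-2-yl)oxiran-2-yl]-4-(triisopropylsilyloxy)phenyl]ethanone F4. Dehydration of the tertiary alcohol with the Burgess reagent in toluene at 50 °C, where only a methyl hydrogen can be lost productively, should install the isopropenyl group and come back to the route at 7.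

Step 4. The phenoxide may open the epoxide sluggishly, may close in the SN2' sense onto the alkene terminus, or may trigger base-induced opening of the benzylic C–O bond followed by rearrangement. The fallback sets out from 7 and closes the same O1–C2 bond by allylic substitution instead of epoxide opening. Ac2O with catalytic n-Bu4NOAc should open the epoxide by acetate attack at allylic C2 with inversion and acetylate the resulting alkoxide, giving (1R,2S)-1-[5-acetyl-2-(triisopropylsilyloxy)phenyl]-3-methylbut-3-ene-1,2-diyl diacetate F5. Treatment of F5 with n-Bu4NF and Pd(PPh3)4 in THF should free the phenoxide and ionise the allylic C2 acetate to a π-allylpalladium complex. Attack of the phenoxide at C2 anti to the metal (Tsuji–Trost allylic etherification, double inversion and so net retention at C2) should come back to the route at 10 with the C3 acetate already in place.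

**Further compounds**
F1 | step 7 | (1R)-1-[(2S,3R)-3-acetoxy-2-(3-chloroprop-1-en-2-yl)-2,3-dihydro-1-benzofuran-5-yl]ethyl (2Z)-2-methylbut-2-enoate | C=C(CCl)[C@@H]1Oc2ccc([C@@H](C)OC(=O)/C(C)=C\C)cc2[C@H]1OC(C)=O
F2 | step 3 | (E)-2-methyl-4-(4,4,5,5-tetramethyl-1,3,2-dioxaborolan-2-yl)but-3-en-2-ol | CC(C)(O)/C=C/B1OC(C)(C)C(C)(C)O1
F3 | step 3 | 1-[3-[(1E)-3-hydroxy-3-methylbut-1-en-1-yl]-4-(triisopropylsilyloxy)phenyl]ethanone | CC(=O)c1ccc(O[Si](C(C)C)(C(C)C)C(C)C)c(/C=C/C(C)(C)O)c1
F4 | step 3 | 1-[3-[(2R,3S)-3-(2-hydroxypropan-2-yl)oxiran-2-yl]-4-(triisopropylsilyloxy)phenyl]ethanone | CC(C)(O)[C@H]1O[C@@H]1c1cc(C(C)=O)ccc1O[Si](C(C)C)(C(C)C)C(C)C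
F5 | step 4 | (1R,2S)-1-[5-acetyl-2-(triisopropylsilyloxy)phenyl]-3-methylbut-3-ene-1,2-diyl diacetate | C=C(C)[C@H](OC(C)=O)[C@H](OC(C)=O)c1cc(C(C)=O)ccc1O[Si](C(C)C)(C(C)C)C(C)C
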